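## Retrosynthetic overview
1. Target 25 comes from the deschloro macrolide 24 by monochlorination at C4, the carbon between the two ketones.
2. 24 comes from the 22-membered trienone 23 by a transannular Diels–Alder reaction (bonds C6–C15 and C7–C12). This one step forms ring A (cyclohexene), ring B (cyclohexane) and ring C (14-membered lactone). 23 is released by oxidising the allylic alcohol 22.
3. 22 comes from the open bis[(E)-alkenyl iodide] 21 by nickel-electrocatalytic reductive ring closure at C13–C14. The 22-membered ring is therefore made first, and this step also creates the diene.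
4. 21 comes from a dianion aldol (C4–C5) between β-keto ester 10 and enal 19.
5. 10 comes from a lactol Wittig reaction that sets the Z,Z-diene (bromo alcohol 1, butenolide 5, keto ester 9). 19 comes from (S)-citronellyl bromide 11 and propyne 12.

Assumptions: 1, 5 and 11 are bought enantiopure (Roche-ester, L-lactic-acid and citronellol series); the C4=C5 enol of the target is drawn as in the given SMILES although keto and enol forms interconvert; atoms are numbered C1 (lactone C=O) to C21 (carbinol carbon) along the macrolide chain, with methyl groups on C2, C8, C16 and C21.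

## Route

Step 1
Reactants: 1 (S)-3-bromo-2-methylpropan-1-ol
Product: 2 (S)-3-bromo-2-methylpropanal
Conditions: Dess–Martin periodinane, CH2Cl2, 0 °C to rt
Reagents that add atoms: none
Why: Dess–Martin oxidation runs under neutral conditions, so the β-bromo aldehyde forms without loss of HBr or epimerisation of C16, the stereocentre bought with 1.

Step 2
Reactants: 2 (S)-3-bromo-2-methylpropanal
Product: 3 (1E,3S)-4-bromo-1-iodo-3-methylbut-1-ene
Conditions: CHI3, CrCl2, THF, 0 °C
Reagents that add atoms: iodoform, C(I)(I)I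
Why: Takai olefination converts the aldehyde into the (E)-alkenyl iodide (C14=C15) under non-basic conditions that leave the primary bromide and C16 untouched.

Step 3
Reactants: 3 (1E,3S)-4-bromo-1-iodo-3-methylbut-1-ene
Product: 4 [(2S,3E)-4-iodo-2-methylbut-3-en-1-yl]triphenylphosphonium bromide
Conditions: PPh3, MeCN, 85 °C, dark
Reagents that add atoms: triphenylphosphine, c1ccccc1P(c1ccccc1)c1ccccc1
Why: SN2 quaternisation of the phosphine occurs only at the primary C(sp3)–Br bond, because an alkenyl iodide does not react with a phosphine without a metal catalyst.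

Step 4
Reactants: 5 (S)-5-methylfuran-2(5H)-one
Product: 6 (5S)-5-methyl-2,5-dihydrofuran-2-ol (anomer mixture)
Conditions: iBu2AlH (1.05 equiv), CH2Cl2, −78 °C; then H2O
Reagents that add atoms: none
Why: Partial lactone reduction stops at the lactol, a ring-closed and therefore geometry-protected form of (Z)-4-hydroxypent-2-enal that carries the bought C21.

Step 5
Reactants: 4 [(2S,3E)-4-iodo-2-methylbut-3-en-1-yl]triphenylphosphonium bromide; 6 (5S)-5-methyl-2,5-dihydrofuran-2-ol
Product: 8 (2S,3Z,5Z,7R,8E)-9-iodo-7-methylnona-3,5,8-trien-2-ol, via phosphorus ylide 7 (not isolated)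
Conditions: KN(SiMe3)2 (2.1 equiv), THF, −78 °C to 0 °C
Reagents that add atoms: none
Why: Salt-free Wittig olefination of the non-stabilised ylide with the ring-opened lactol gives C17=C18 as the Z alkene under kinetic control, C19=C20 keeps the Z geometry it had in the ring, and no stereocentre is touched.

Step 6
Reactants: 8 (2S,3Z,5Z,7R,8E)-9-iodo-7-methylnona-3,5,8-trien-2-ol; 9 ethyl 2-methyl-3-oxobutanoate
Product: 10 (2S,3Z,5Z,7R,8E)-9-iodo-7-methylnona-3,5,8-trien-2-yl 2-methyl-3-oxobutanoate (C2 epimers)
Conditions: 9 (3 equiv), DMAP (0.3 equiv), 4 Å MS, PhMe, 105 °C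
Reagents that add atoms: none
Why: DMAP-catalysed transesterification of a β-keto ester acylates the secondary alcohol with retention at C21, and C2 is a labile epimer mixture at this stage.

Step 7
Reactants: 11 (S)-citronellyl bromide; 12 propyne
Product: 14 (6R)-6,10-dimethylundec-9-en-1-yne, via 1,3-dilithiopropyne 13 (not isolated)
Conditions: 12, n-BuLi (2 equiv), TMEDA, THF, −78 to 0 °C; then 11, 0 °C to rt; H2O
Reagents that add atoms: none
Why: SN2 alkylation of 1,3-dilithiopropyne at its more basic propargylic carbon adds C11–C13 and leaves the bought C8 untouched.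

Step 8
Reactants: 14 (6R)-6,10-dimethylundec-9-en-1-yne
Product: 16 (1E,6R)-1-iodo-6,10-dimethylundeca-1,9-diene, via alkenylzirconocene chloride 15 (not isolated)
Conditions: Cp2Zr(H)Cl, THF, rt; then I2, 0 °C
Reagents that add atoms: iodine, II
Why: In this hydrozirconation–iodination, syn addition to the terminal alkyne (the trisubstituted alkene is inert) followed by iodinolysis with retention gives the (E)-alkenyl iodide.

Step 9
Reactants: 16 (1E,6R)-1-iodo-6,10-dimethylundeca-1,9-diene
Product: 18 (4R,8E)-9-iodo-4-methylnon-8-enal, via secondary ozonide 17 (not isolated)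
Conditions: O3, CH2Cl2, −78 °C (Sudan Red 7B end point); then Me2S
Reagents that add atoms: ozone, [O-][O+]=O
Why: Ozonolysis stopped at a dye end point cleaves the electron-rich trisubstituted alkene in preference to the electron-poor iodoalkene, and reductive work-up gives the C5 aldehyde.

Step 10
Reactants: 18 (4R,8E)-9-iodo-4-methylnon-8-enal
Product: 19 (2E,4R,8E)-9-iodo-4-methylnona-2,8-dienal
Conditions: IBX, DMSO–PhF, 70 °C
Reagents that add atoms: none
Why: IBX α,β-dehydrogenation through the enol gives the thermodynamic (E)-enal (C6=C7), and C8 is only γ to the carbonyl and is kept.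

Step 11
Reactants: 10 (2S,3Z,5Z,7R,8E)-9-iodo-7-methylnona-3,5,8-trien-2-yl 2-methyl-3-oxobutanoate; 19 (2E,4R,8E)-9-iodo-4-methylnona-2,8-dienal
Product: 21 (2S,3Z,5Z,7R,8E)-9-iodo-7-methylnona-3,5,8-trien-2-yl (6E,8R,12E)-5-hydroxy-13-iodo-2,8-dimethyl-3-oxotrideca-6,12-dienoate (C2 and C5 epimers), via dilithium dianion 20 (not isolated)
Conditions: LiN(iPr)2 (2.1 equiv), THF, −78 to −30 °C; then 19, −78 °C; AcOH
Reagents that add atoms: none
Why: In this β-keto ester dianion aldol addition, the more reactive terminal C4 carbanion adds 1,2 to the enal and forms C4–C5, and the new C5 carbinol mixture does not matter because it is oxidised in step 13.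

Step 12
Reactants: 21 open bis[(E)-alkenyl iodide]
Product: 22 22-membered macrolactone (6E,12E,14E,17Z,19Z)-5-hydroxy-3-oxo pentaene with 8R 16S 21S configuration (C2 and C5 epimers)
Conditions: NiBr2(dme) (20 mol %), 4,4'-di-tert-butyl-2,2'-bipyridine (24 mol %), LiBr (0.1 M), DMA, Zn anode, Ni-foam cathode, undivided cell, 3 mA, 2.4 F/mol, 21 added over 10 h to 1 mM, rt, dark
Reagents that add atoms: none
Why: Proposed new method: cathodically formed zerovalent nickel inserts into one C(sp2)–I bond with retention, the divalent alkenylnickel is reduced by one electron at the cathode to the monovalent state, this inserts into the second C(sp2)–I bond of the same molecule, and the trivalent dialkenylnickel reductively eliminates to form C13–C14, closing the 22-membered ring and creating the (12E,14E)-diene, with oligomers suppressed by keeping both nickel and free substrate dilute; the closest known reactions are nickel-catalysed electroreductive homocoupling of alkenyl halides to 1,3-dienes and nickel-mediated reductive aryl–aryl macrocyclisation, and no stereocentre is formed or touched.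

Step 13
Reactants: 22 22-membered allylic alcohol macrolactone
Product: 24 deschloro macrolide (2S,6R,7R,8R,12S,15S,16R,21S) with trans-decalin and 14-membered Z,Z-dienyl lactone, via macrocyclic trienone 23 (not isolated)
Conditions: MnO2, CH2Cl2, rt; filter; PhMe, 60 °C
Reagents that add atoms: none
Why: Allylic oxidation turns C6=C7 into an enone dienophile inside the ring, and the transannular Diels–Alder reaction of the (12E,14E)-diene (the Z,Z-diene cannot reach s-cis) through the endo chair-like transition state gives the trans-decalin with H6/H7 trans and the C5 and C16 substituents cis; the face is set by the bought C16, whose C–H lies in the plane of both flanking alkenes to avoid A1,3 strain with the Z C17=C18 bond so that the chain carrying the dienophile leaves over one diene face only, the bought C8 then carries its methyl axial, and the labile C2 settles under thermodynamic control.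

Step 14
Reactants: 24 deschloro macrolide
Product: 25 target CNP0477386.1 (4-chloro-5-hydroxy-4-en-3-one form)
Conditions: N-chlorosuccinimide (1.0 equiv), 2,6-lutidine, CH2Cl2, −20 °C
Reagents that add atoms: N-chlorosuccinimide, O=C1CCC(=O)N1Cl
Why: Electrophilic α-chlorination attacks the most enolised carbon, C4 between the two ketones, one equivalent stops at the monochloride, which rests as the enol drawn, and the weak base lets the labile C2 stay in its thermodynamic (S) configuration within the rigid ring.

## Compound list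
1 | (S)-3-bromo-2-methylpropan-1-ol | BrC[C@@H](C)CO | starting material
2 | (S)-3-bromo-2-methylpropanal | BrC[C@@H](C)C=O | intermediate
3 | (1E,3S)-4-bromo-1-iodo-3-methylbut-1-ene | BrC[C@@H](C)/C=C/I | intermediate
4 | [(2S,3E)-4-iodo-2-methylbut-3-en-1-yl]triphenylphosphonium bromide | [Br-].c1ccccc1[P+](c1ccccc1)(c1ccccc1)C[C@@H](C)/C=C/I | intermediate
5 | (S)-5-methylfuran-2(5H)-one | C[C@H]1C=CC(=O)O1 | starting material
6 | (5S)-5-methyl-2,5-dihydrofuran-2-ol | C[C@H]1C=CC(O)O1 | intermediate
7 | [(2S,3E)-4-iodo-2-methylbut-3-enylidene]triphenylphosphorane | c1ccccc1P(c1ccccc1)(c1ccccc1)=C[C@@H](C)/C=C/I | intermediate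
8 | (2S,3Z,5Z,7R,8E)-9-iodo-7-methylnona-3,5,8-trien-2-ol | O[C@@H](C)/C=C\C=C/[C@@H](C)/C=C/I | intermediate
9 | ethyl 2-methyl-3-oxobutanoate | CCOC(=O)C(C)C(C)=O | starting material
10 | (2S,3Z,5Z,7R,8E)-9-iodo-7-methylnona-3,5,8-trien-2-yl 2-methyl-3-oxobutanoate | CC(=O)C(C)C(=O)O[C@@H](C)/C=C\C=C/[C@@H](C)/C=C/I | intermediate
11 | (S)-citronellyl bromide, (3S)-8-bromo-2,6-dimethyloct-2-ene | BrCC[C@@H](C)CCC=C(C)C | starting material
12 | propyne | CC#C | starting material
13 | 1,3-dilithiopropyne | [Li]CC#C[Li] | intermediate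
14 | (6R)-6,10-dimethylundec-9-en-1-yne | C#CCCC[C@@H](C)CCC=C(C)C | intermediate
15 | chlorobis(cyclopentadienyl)[(1E,6R)-6,10-dimethylundeca-1,9-dien-1-yl]zirconium | Cl[Zr](/C=C/CCC[C@@H](C)CCC=C(C)C)(C1C=CC=C1)C1C=CC=C1 | intermediate
16 | (1E,6R)-1-iodo-6,10-dimethylundeca-1,9-diene | I/C=C/CCC[C@@H](C)CCC=C(C)C | intermediate
17 | 3-[(3R,7E)-8-iodo-3-methyloct-7-en-1-yl]-5,5-dimethyl-1,2,4-trioxolane | I/C=C/CCC[C@@H](C)CCC1OOC(C)(C)O1 | intermediate
18 | (4R,8E)-9-iodo-4-methylnon-8-enal | I/C=C/CCC[C@@H](C)CCC=O | intermediate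
19 | (2E,4R,8E)-9-iodo-4-methylnona-2,8-dienal | I/C=C/CCC[C@@H](C)/C=C/C=O | intermediate
20 | dilithium dienediolate (dianion) of 10 | C=C(O[Li])C(C)=C(O[Li])O[C@@H](C)/C=C\C=C/[C@@H](C)/C=C/I | intermediate
21 | open bis[(E)-alkenyl iodide], 5-hydroxy-3-oxo ester (name as in step 11) | CC(C(=O)O[C@@H](C)/C=C\C=C/[C@@H](C)/C=C/I)C(=O)CC(O)/C=C/[C@H](C)CCC/C=C/I | intermediate
22 | 22-membered macrolactone, 5-hydroxy-3-oxo, (6E,12E,14E,17Z,19Z), 8R,16S,21S | CC1C(=O)O[C@@H](C)/C=C\C=C/[C@@H](C)/C=C/C=C/CCC[C@@H](C)/C=C/C(O)CC1=O | intermediate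
23 | 22-membered macrolactone, 3,5-dioxo trienone, same alkene geometries and stereocentres as 22 | CC1C(=O)O[C@@H](C)/C=C\C=C/[C@@H](C)/C=C/C=C/CCC[C@@H](C)/C=C/C(=O)CC1=O | intermediate
24 | deschloro macrolide (drawn as 3,5-diketone), 2S,6R,7R,8R,12S,15S,16R,21S; trans-decalin with axial C8 methyl | C[C@@H]1C(=O)O[C@@H](C)/C=C\C=C/[C@@H](C)[C@@H]2C=C[C@@H]3CCC[C@@H](C)[C@H]3[C@@H]2C(=O)CC1=O | intermediate
25 | CNP0477386.1, the 4-chloro enol of 24 | C[C@@H]1C(=O)O[C@@H](C)/C=C\C=C/[C@@H](C)[C@@H]2C=C[C@@H]3CCC[C@@H](C)[C@H]3[C@@H]2/C(O)=C(/Cl)C1=O | target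

## Step count and weak points
Total steps: 14. Longest linear sequence: 9 (steps 1, 2, 3, 5, 6, 11, 12, 13, 14).

**Step 12 (the proposed new step).**
- Risks: the acidic β-keto ester may cause protodeiodination or bind nickel, the substrate may oligomerise, and some E geometry may be lost.
- The fallback sets out from 14 (and uses dianion 20 made from 10) and comes back at 22. It replaces the reductive coupling by a polarity-differentiated Suzuki–Miyaura macrocyclisation, which is known chemistry.
- Hydroboration of 14 with pinacolborane (Cp2Zr(H)Cl as catalyst) gives the (E)-alkenyl pinacolboronate F1, selective ozonolysis as in step 9 gives the boronate aldehyde F2, IBX as in step 10 gives the boronate enal F3, and addition of dianion 20 as in step 11 gives the iodide–boronate seco ester F4. Pd(PPh3)4 and Cs2CO3 in THF–H2O at high dilution then close C13–C14 to give 22.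

**Step 13.**
- Risks: the axial C8 methyl costs roughly 1–1.5 kcal/mol in the required transition state. This could erode or overturn the facial bias from C16, and exo (cis-fused) adducts may also appear.
- The fallback sets out from 2 (and uses F3) and comes back at 24. It adds a removable bromine at C14 as a conformational lock.
- Ramirez olefination of 2 (CBr4, PPh3) gives (3S)-1,1,4-tribromo-3-methylbut-1-ene F5, PPh3 gives the phosphonium bromide F6, a Wittig reaction with 6 as in step 5 gives the dibromo trienol F7, and transesterification with 9 as in step 6 gives the β-keto ester F8.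
- The dianion of F8 adds to F3 to give the dibromide–boronate seco ester F9. Suzuki–Miyaura closure with zerovalent palladium at the bromine trans to C16 gives the macrocyclic (14Z)-14-bromodiene alcohol F10, and MnO2 gives the 14-bromo trienone F11.
- In F11 the bromine is cis to C16, and A1,3 strain allows only the rotamer with the C16–H inside. The cycloaddition therefore gives the 14-bromo tricycle F12, and Pd(PPh3)4/Bu3SnH hydrodebromination gives 24.

**Step 11.**
- Risks: the strongly basic dianion may attack the alkenyl iodides, trigger a Carroll rearrangement of the dienyl ester, or add 1,4.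
- The fallback sets out from 10 and comes back at 21, moving from basic to Lewis-acidic bond formation.
- Me3SiCl/Et3N followed by LiN(iPr)2/Me3SiCl converts 10 into the 1,3-bis(trimethylsilyloxy)diene F13. A BF3·OEt2-mediated vinylogous Mukaiyama aldol addition of F13 to 19 at −78 °C gives 21 after aqueous work-up.

## Further compounds
F1 | step 12 | 2-[(1E,6R)-6,10-dimethylundeca-1,9-dien-1-yl]-4,4,5,5-tetramethyl-1,3,2-dioxaborolane | CC1(C)OB(/C=C/CCC[C@@H](C)CCC=C(C)C)OC1(C)C
F2 | step 12 | (4R,8E)-4-methyl-9-(4,4,5,5-tetramethyl-1,3,2-dioxaborolan-2-yl)non-8-enal | CC1(C)OB(/C=C/CCC[C@@H](C)CCC=O)OC1(C)C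
F3 | step 12 | (2E,4R,8E)-4-methyl-9-(4,4,5,5-tetramethyl-1,3,2-dioxaborolan-2-yl)nona-2,8-dienal | CC1(C)OB(/C=C/CCC[C@@H](C)/C=C/C=O)OC1(C)C
F4 | step 12 | analogue of 21 with pinacolboronate in place of iodine at C13 | CC(C(=O)O[C@@H](C)/C=C\C=C/[C@@H](C)/C=C/I)C(=O)CC(O)/C=C/[C@H](C)CCC/C=C/B1OC(C)(C)C(C)(C)O1
F5 | step 13 | (3S)-1,1,4-tribromo-3-methylbut-1-ene | BrC[C@@H](C)C=C(Br)Br
F6 | step 13 | [(2S)-4,4-dibromo-2-methylbut-3-en-1-yl]triphenylphosphonium bromide | [Br-].c1ccccc1[P+](c1ccccc1)(c1ccccc1)C[C@@H](C)C=C(Br)Br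
F7 | step 13 | (2S,3Z,5Z,7R)-9,9-dibromo-7-methylnona-3,5,8-trien-2-ol | O[C@@H](C)/C=C\C=C/[C@@H](C)C=C(Br)Br
F8 | step 13 | 2-methyl-3-oxobutanoate of F7 | CC(=O)C(C)C(=O)O[C@@H](C)/C=C\C=C/[C@@H](C)C=C(Br)Br
F9 | step 13 | analogue of F4 with CBr2 in place of CHI at C14 | CC(C(=O)O[C@@H](C)/C=C\C=C/[C@@H](C)C=C(Br)Br)C(=O)CC(O)/C=C/[C@H](C)CCC/C=C/B1OC(C)(C)C(C)(C)O1
F10 | step 13 | (14Z)-14-bromo derivative of 22 | CC1C(=O)O[C@@H](C)/C=C\C=C/[C@@H](C)/C=C(\Br)/C=C/CCC[C@@H](C)/C=C/C(O)CC1=O
F11 | step 13 | (14Z)-14-bromo derivative of 23 | CC1C(=O)O[C@@H](C)/C=C\C=C/[C@@H](C)/C=C(\Br)/C=C/CCC[C@@H](C)/C=C/C(=O)CC1=O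
F12 | step 13 | 14-bromo derivative of 24 | C[C@@H]1C(=O)O[C@@H](C)/C=C\C=C/[C@@H](C)[C@@H]2C(Br)=C[C@@H]3CCC[C@@H](C)[C@H]3[C@@H]2C(=O)CC1=O
F13 | step 11 | 1,3-bis(trimethylsilyloxy)diene of 10 | C=C(O[Si](C)(C)C)C(C)=C(O[Si](C)(C)C)O[C@@H](C)/C=C\C=C/[C@@H](C)/C=C/I
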